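**Strategy.** The route rests on cutting the pyran ring of the 2H-chromene at O1–C2 and C3–C4: C2 with its methyl group and CH2O arm plus C3 are 2-methylprop-2-en-1-ol, and C4 is the formyl carbon of a salicylaldehyde whose phenol oxygen becomes O1. The key step ties the arm oxygen to C4 as an oxocarbenium ion and lets the alkene add across C4 and O1, which closes the pyran and a sacrificial oxolane bridge and sets C2 through C4 under chiral acid control. Its precursor is 5-acetyl-2-hydroxy-4-(triisopropylsilyloxy)benzaldehyde, with the para oxygen capped so that only the ortho-quinone methide pathway is open; acylative bridge opening then delivers the ester and the C3–C4 alkene.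

Key step: step 3

Remark on the chemistry: which antipode of the chiral acid leads to the (2R,4R) adduct cannot be derived for this new substrate class, so the (S,S) acid is written and its mirror image is taken if a first run shows the opposite sense; chroman numbering (O1, C2, C3, C4, C4a, C5 to C8, C8a) is used for the bicyclic compounds.

**Route**

Step 1
Reactants: 1 5-bromo-2,4-dihydroxybenzaldehyde
Product: 2 5-bromo-2-hydroxy-4-(triisopropylsilyloxy)benzaldehyde
Conditions: TIPSCl (1.05 equiv), imidazole, DMF, 0 °C to rt
Reagents that add atoms: triisopropylsilyl chloride, CC(C)[Si](Cl)(C(C)C)C(C)C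
Why: Selective O-silylation should occur at the 4-OH, which is para to the formyl group, acidic and not hydrogen-bonded, whereas the 2-OH is locked in a chelate with the aldehyde, so one equivalent of the bulky silyl chloride caps only the oxygen that later becomes O7.

Step 2
Reactants: 2 5-bromo-2-hydroxy-4-(triisopropylsilyloxy)benzaldehyde
Product: 4 5-acetyl-2-hydroxy-4-(triisopropylsilyloxy)benzaldehyde, via enol ether 3 (not isolated)
Conditions: tributyl(1-ethoxyvinyl)stannane (1.5 equiv), Pd(PPh3)4 (5 mol%), toluene, 100 °C; then 1 M HCl, THF, rt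
Reagents that add atoms: tributyl(1-ethoxyvinyl)stannane, CCCC[Sn](CCCC)(CCCC)C(=C)OCC; water, O
Why: Stille coupling with an acetyl anion equivalent runs under neutral conditions that tolerate the aldehyde and the chelated phenol, and the aryl enol ether should be hydrolysed by dilute acid to the methyl ketone much faster than the aryl silyl ether is attacked.

Step 3
Reactants: 4 5-acetyl-2-hydroxy-4-(triisopropylsilyloxy)benzaldehyde; 5 2-methylprop-2-en-1-ol
Product: 8 (2R,4R)-6-acetyl-2-methyl-7-(triisopropylsilyloxy)-2,4-(epoxymethano)chroman, via mixed hemiacetal 6 (not isolated), via oxocarbenium ion 7 (not isolated)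
Conditions: 5 (3 equiv), (S,S)-imidodiphosphoric acid from 3,3'-bis(2,4,6-triethylphenyl)-BINOL (5 mol%), 5 Å MS, toluene, 0 °C to rt
Reagents that add atoms: none
Why: Proposed new method: the acid condenses the formyl group of 4 with 5 to hemiacetal 6 and ionises it to the O-methallyl oxocarbenium ion 7, the protonated form of an ortho-quinone methide, which is held in a contact ion pair with the chiral imidodiphosphate through the hydrogen bond of the ortho phenol; the terminal alkene CH2 then bonds to the oxocarbenium carbon (C4) and the tertiary cationic centre that develops at C2 is captured by the phenol oxygen O1 in one asynchronous [4+2] event. The closest known reaction types are chiral Brønsted acid catalysed hetero-Diels–Alder additions of ortho-quinone methides to 1,1-disubstituted alkenes, the fused-mode intramolecular variants that start from salicylaldehydes and unsaturated alcohols, and Prins cyclisations of salicylaldehyde-derived oxocarbenium ions, whereas the two-atom C4–O–CH2 tether that enforces the bridged mode is without precedent. The oxolane ring closes by C–C bond formation (C3 onto C4, formally 5-endo at the alkene, accessible here because it is one half of the cycloaddition) and the pyran ring closes by C–O bond formation (O1 onto C2, six-membered), which gives the benzo-fused dioxabicyclo[3.2.1]octane. The configuration at C4 is set by the chiral counter-anion, which leaves one face of the planar oxocarbenium carbon open to the alkene, and the configuration at C2 is dictated by C4 because the CH2–O bridge must lie on the face of the pyran that carries the C4 oxygen, so 4R forces 2R. The step needs enantiofacial selectivity (from the catalyst), Markovnikov orientation (O1 to the methyl-bearing carbon, secured by the tertiary cation), linear annulation (secured because the formyl carbon is already bonded to C4a) and chemoselectivity for the aldehyde over the acetyl group, which the substrate secures because only the formyl group has a free ortho phenol while the silyl cap on the para oxygen shuts off ketone-derived and para-quinone methide pathways.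

Step 4
Reactants: 9 ferulic acid, (E)-3-(4-hydroxy-3-methoxyphenyl)prop-2-enoic acid
Product: 11 (E)-3-[4-(tert-butyldimethylsilyloxy)-3-methoxyphenyl]prop-2-enoic acid, via bis-silyl derivative 10 (not isolated)
Conditions: TBSCl (2.3 equiv), imidazole, DMF, rt; then AcOH/THF/H2O (3:1:1), rt
Reagents that add atoms: tert-butyldimethylsilyl chloride, CC(C)(C)[Si](C)(C)Cl
Why: Exhaustive silylation followed by selective solvolysis of the far more labile silyl ester is the standard way to a phenol-protected cinnamic acid and leaves the E alkene untouched.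

Step 5
Reactants: 11 (E)-3-[4-(tert-butyldimethylsilyloxy)-3-methoxyphenyl]prop-2-enoic acid
Product: 12 (E)-3-[4-(tert-butyldimethylsilyloxy)-3-methoxyphenyl]prop-2-enoyl chloride
Conditions: (COCl)2, DMF (cat.), CH2Cl2, 0 °C to rt; evaporate, use crude
Reagents that add atoms: oxalyl chloride, O=C(Cl)C(=O)Cl
Why: Chlorination of the acid through the Vilsmeier-type chloroiminium species formed from oxalyl chloride and catalytic DMF gives the acid chloride under conditions in which the aryl silyl ether and the E alkene are stable.

Step 6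
Reactants: 8 (2R,4R)-6-acetyl-2-methyl-7-(triisopropylsilyloxy)-2,4-(epoxymethano)chroman; 12 (E)-3-[4-(tert-butyldimethylsilyloxy)-3-methoxyphenyl]prop-2-enoyl chloride
Product: 14 [(2R)-6-acetyl-2-methyl-7-(triisopropylsilyloxy)-2H-chromen-2-yl]methyl (E)-3-[4-(tert-butyldimethylsilyloxy)-3-methoxyphenyl]prop-2-enoate, via 4-chlorochroman ester 13 (not isolated)
Conditions: Sc(OTf)3 (5 mol%), CH2Cl2, −20 to 0 °C; then i-Pr2NEt, 0 °C to rt
Reagents that add atoms: none
Why: This is a Lewis-acid-promoted acylative cleavage of a benzylic cyclic ether by an acyl chloride followed by dehydrohalogenation: the bridging oxygen is the only dialkyl ether oxygen, its acyloxonium ion should break at the C4–O bond because the C4 cation is stabilised by O1 and the para silyloxy group while bridgehead C2 cannot ionise, and the labile 4-chloride loses HCl across C3–C4 on adding base, so the ester and the alkene form together, C2 keeps its configuration and the C4 centre is erased.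

Step 7
Reactants: 14 [(2R)-6-acetyl-2-methyl-7-(triisopropylsilyloxy)-2H-chromen-2-yl]methyl (E)-3-[4-(tert-butyldimethylsilyloxy)-3-methoxyphenyl]prop-2-enoate
Product: 15 [(2R)-6-acetyl-7-hydroxy-2-methyl-2H-chromen-2-yl]methyl (E)-3-(4-hydroxy-3-methoxyphenyl)prop-2-enoate (CNP0375196.1)
Conditions: TBAF, AcOH, THF, 0 °C, subdued light
Reagents that add atoms: none
Why: Fluoride-induced cleavage of aryl silyl ethers, buffered with acetic acid so that the phenoxides are protonated as they form, should free both phenols while the cinnamate ester, the chromene and the quaternary C2 centre, which has no acidic hydrogen and no ionisation pathway under these conditions, remain untouched.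

**Compound list**

1 | 5-bromo-2,4-dihydroxybenzaldehyde | O=Cc1cc(Br)c(O)cc1O | starting material
2 | 5-bromo-2-hydroxy-4-(triisopropylsilyloxy)benzaldehyde | O=Cc1cc(Br)c(O[Si](C(C)C)(C(C)C)C(C)C)cc1O | intermediate
3 | 5-(1-ethoxyethenyl)-2-hydroxy-4-(triisopropylsilyloxy)benzaldehyde | CCOC(=C)c1cc(C=O)c(O)cc1O[Si](C(C)C)(C(C)C)C(C)C | intermediate (not isolated)
4 | 5-acetyl-2-hydroxy-4-(triisopropylsilyloxy)benzaldehyde | CC(=O)c1cc(C=O)c(O)cc1O[Si](C(C)C)(C(C)C)C(C)C | intermediate
5 | 2-methylprop-2-en-1-ol | C=C(C)CO | starting material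
6 | 1-{4-hydroxy-5-[hydroxy(2-methylprop-2-enyloxy)methyl]-2-(triisopropylsilyloxy)phenyl}ethanone, mixed hemiacetal, both configurations at the hemiacetal carbon | CC(=O)c1cc(C(O)OCC(C)=C)c(O)cc1O[Si](C(C)C)(C(C)C)C(C)C | intermediate (not isolated)
7 | (E)-O-(2-methylprop-2-enyl) oxocarbenium ion of 4, cation of the ion pair with the chiral imidodiphosphate | CC(=O)c1cc(/C=[O+]/CC(C)=C)c(O)cc1O[Si](C(C)C)(C(C)C)C(C)C | intermediate (not isolated)
8 | (2R,4R)-6-acetyl-2-methyl-7-(triisopropylsilyloxy)-2,4-(epoxymethano)chroman, bridge CH2 on C2 and bridge O on C4 | C[C@@]12C[C@@H](OC1)c1cc(C(C)=O)c(O[Si](C(C)C)(C(C)C)C(C)C)cc1O2 | intermediate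
9 | ferulic acid, (E)-3-(4-hydroxy-3-methoxyphenyl)prop-2-enoic acid | COc1cc(/C=C/C(=O)O)ccc1O | starting material
10 | tert-butyldimethylsilyl (E)-3-[4-(tert-butyldimethylsilyloxy)-3-methoxyphenyl]prop-2-enoate | COc1cc(/C=C/C(=O)O[Si](C)(C)C(C)(C)C)ccc1O[Si](C)(C)C(C)(C)C | intermediate (not isolated)
11 | (E)-3-[4-(tert-butyldimethylsilyloxy)-3-methoxyphenyl]prop-2-enoic acid | COc1cc(/C=C/C(=O)O)ccc1O[Si](C)(C)C(C)(C)C | intermediate
12 | (E)-3-[4-(tert-butyldimethylsilyloxy)-3-methoxyphenyl]prop-2-enoyl chloride | COc1cc(/C=C/C(=O)Cl)ccc1O[Si](C)(C)C(C)(C)C | intermediate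
13 | [(2R)-6-acetyl-4-chloro-2-methyl-7-(triisopropylsilyloxy)chroman-2-yl]methyl (E)-3-[4-(tert-butyldimethylsilyloxy)-3-methoxyphenyl]prop-2-enoate, both C4 epimers | COc1cc(/C=C/C(=O)OC[C@@]2(C)CC(Cl)c3cc(C(C)=O)c(O[Si](C(C)C)(C(C)C)C(C)C)cc3O2)ccc1O[Si](C)(C)C(C)(C)C | intermediate (not isolated)
14 | [(2R)-6-acetyl-2-methyl-7-(triisopropylsilyloxy)-2H-chromen-2-yl]methyl (E)-3-[4-(tert-butyldimethylsilyloxy)-3-methoxyphenyl]prop-2-enoate | COc1cc(/C=C/C(=O)OC[C@@]2(C)C=Cc3cc(C(C)=O)c(O[Si](C(C)C)(C(C)C)C(C)C)cc3O2)ccc1O[Si](C)(C)C(C)(C)C | intermediate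
15 | [(2R)-6-acetyl-7-hydroxy-2-methyl-2H-chromen-2-yl]methyl (E)-3-(4-hydroxy-3-methoxyphenyl)prop-2-enoate | COc1cc(/C=C/C(=O)OC[C@@]2(C)C=Cc3cc(C(C)=O)c(O)cc3O2)ccc1O | target

**Step count and risks**

Total step count: 7. Longest linear sequence: 5 (steps 1, 2, 3, 6, 7).

Steps most likely to fail:

1. Step 3 (Proposed new method). The oxocarbenium ion may be drained into the bis(methallyl) acetal, or it may lose a proton after C–C bond formation instead of closing the pyran, or the ion pair may discriminate the two faces poorly. The fallback uses known chemistry, building the stereocentre by asymmetric allylic etherification and closing the ring by metathesis. It sets out from 4, whose free phenol is added to 2-methyl-2-vinyloxirane (CC1(C=C)CO1) with Pd2(dba)3·CHCl3 and the antipode of the DACH-phenyl Trost ligand that delivers the (R) ether (CH2Cl2, rt, dynamic kinetic asymmetric etherification at the more substituted allyl terminus), giving 5-acetyl-2-{[(2R)-1-hydroxy-2-methylbut-3-en-2-yl]oxy}-4-(triisopropylsilyloxy)benzaldehyde F1. The primary alcohol is acylated with 12 (Et3N, DMAP, CH2Cl2, 0 °C) to (2R)-2-[4-acetyl-2-formyl-5-(triisopropylsilyloxy)phenoxy]-2-methylbut-3-en-1-yl (E)-3-[4-(tert-butyldimethylsilyloxy)-3-methoxyphenyl]prop-2-enoate F2. The aldehyde is methylenated in preference to the ketone by a Wittig reaction (Ph3P=CH2, THF, −78 °C) to (2R)-2-[4-acetyl-2-ethenyl-5-(triisopropylsilyloxy)phenoxy]-2-methylbut-3-en-1-yl (E)-3-[4-(tert-butyldimethylsilyloxy)-3-methoxyphenyl]prop-2-enoate F3. Ring-closing metathesis with second-generation Grubbs catalyst, RuCl2(=CHPh)(H2IMes)(PCy3) (CH2Cl2, 40 °C), then forms the C3–C4 alkene and comes back to the route at 14.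

2. Step 6. Acylation of the hindered bridging oxygen by the conjugated acid chloride may be slow, so that the Lewis acid instead strips a silyl group or, once the chromene has formed, ionises its allylic C2–O1 bond and erodes the configuration at C2. The fallback separates bridge opening from ester formation. It sets out from 8, in which bromotrimethylsilane (CH2Cl2, −40 °C) cleaves the benzylic C4–O bond to [(2R)-6-acetyl-4-bromo-2-methyl-7-(triisopropylsilyloxy)chroman-2-yl]methyl trimethylsilyl ether F4. DBU (CH2Cl2, 0 °C) removes HBr to give [(2R)-6-acetyl-2-methyl-7-(triisopropylsilyloxy)-2H-chromen-2-yl]methyl trimethylsilyl ether F5. A citric acid work-up hydrolyses the trimethylsilyl ether to 1-[(2R)-2-(hydroxymethyl)-2-methyl-7-(triisopropylsilyloxy)-2H-chromen-6-yl]ethanone F6. This alcohol is acylated with 12 under basic conditions (Et3N, DMAP, CH2Cl2, 0 °C) and comes back to the route at 14.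

3. Step 2. The acid-sensitive alkoxyvinylstannane may be protodestannylated by the acidic phenol, oxidative addition next to the bulky silyl ether may be slow, or the silyl ether may be lost during the acid hydrolysis. The fallback unveils the acetyl group by alkene cleavage instead of enol ether hydrolysis. It sets out from 2: Suzuki–Miyaura coupling with isopropenylboronic acid pinacol ester (PdCl2(dppf), K3PO4, dioxane/H2O, 80 °C) gives 2-hydroxy-5-(prop-1-en-2-yl)-4-(triisopropylsilyloxy)benzaldehyde F7. Lemieux–Johnson cleavage of its 1,1-disubstituted alkene (OsO4 cat., NaIO4, 2,6-lutidine, dioxane/H2O, rt) comes back to the route at 4.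

Further compounds
F1 | step 3 | 5-acetyl-2-{[(2R)-1-hydroxy-2-methylbut-3-en-2-yl]oxy}-4-(triisopropylsilyloxy)benzaldehyde | CC(=O)c1cc(C=O)c(O[C@@](C)(CO)C=C)cc1O[Si](C(C)C)(C(C)C)C(C)C
F2 | step 3 | (2R)-2-[4-acetyl-2-formyl-5-(triisopropylsilyloxy)phenoxy]-2-methylbut-3-en-1-yl (E)-3-[4-(tert-butyldimethylsilyloxy)-3-methoxyphenyl]prop-2-enoate | COc1cc(/C=C/C(=O)OC[C@@](C)(C=C)Oc2cc(O[Si](C(C)C)(C(C)C)C(C)C)c(C(C)=O)cc2C=O)ccc1O[Si](C)(C)C(C)(C)C
F3 | step 3 | (2R)-2-[4-acetyl-2-ethenyl-5-(triisopropylsilyloxy)phenoxy]-2-methylbut-3-en-1-yl (E)-3-[4-(tert-butyldimethylsilyloxy)-3-methoxyphenyl]prop-2-enoate | COc1cc(/C=C/C(=O)OC[C@@](C)(C=C)Oc2cc(O[Si](C(C)C)(C(C)C)C(C)C)c(C(C)=O)cc2C=C)ccc1O[Si](C)(C)C(C)(C)C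
F4 | step 6 | [(2R)-6-acetyl-4-bromo-2-methyl-7-(triisopropylsilyloxy)chroman-2-yl]methyl trimethylsilyl ether, both C4 epimers | C[Si](C)(C)OC[C@@]1(C)CC(Br)c2cc(C(C)=O)c(O[Si](C(C)C)(C(C)C)C(C)C)cc2O1
F5 | step 6 | [(2R)-6-acetyl-2-methyl-7-(triisopropylsilyloxy)-2H-chromen-2-yl]methyl trimethylsilyl ether | C[Si](C)(C)OC[C@@]1(C)C=Cc2cc(C(C)=O)c(O[Si](C(C)C)(C(C)C)C(C)C)cc2O1
F6 | step 6 | 1-[(2R)-2-(hydroxymethyl)-2-methyl-7-(triisopropylsilyloxy)-2H-chromen-6-yl]ethanone | OC[C@@]1(C)C=Cc2cc(C(C)=O)c(O[Si](C(C)C)(C(C)C)C(C)C)cc2O1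
F7 | step 2 | 2-hydroxy-5-(prop-1-en-2-yl)-4-(triisopropylsilyloxy)benzaldehyde | CC(=C)c1cc(C=O)c(O)cc1O[Si](C(C)C)(C(C)C)C(C)C
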